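**Strategy**

The synthesis rests on breaking the oxindole C3–C3a bond. A CH2 links oxindole C3 to pyrazinone C6, so the anilide of a 3-(pyrazin-2-yl)acrylic acid is a 2-alkenylazine once the pyrazinone is carried as its lactim ether and N1 is a pyridine-type nitrogen. A rhodium catalyst then transfers the ortho aryl carbon to the future C3, which closes the five-membered lactam 5-exo, creates the (S) centre and leaves the CH2 after protonation of the N1-stabilised aza-enolate. The precursor is a single N–aryl atropisomer of an N-(2,4,6-trimethoxybenzyl)-N-(2-boryl-6-prenylphenyl) (E)-acrylamide, made from an aminoboronate and a pyrazinylacrylic acid.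

Key step: step 11

**Remarks on the chemistry (assumptions and design choices)**

- Assumption: the axis descriptor of the productive atropisomer (aR, from a model of the syn-insertion) and the matched enantiomer of the diene ligand are not predictable with certainty. Both are fixed by a pilot cyclisation of each atropisomer and correlation of the configuration of 17.
- The N–aryl bond of an N-benzyl 2,6-disubstituted anilide is a configurationally stable axis. Each atropisomer can cyclise to one C3 configuration only, so a chiral catalyst acting on the racemic axis could at best resolve it. The precursor is therefore used as one atropisomer. The other can be equilibrated thermally (o-xylene, about 140 °C) and separated again.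
- The oxindole nitrogen carries a 2,4,6-trimethoxybenzyl group, which should ionise in dilute TFA at room temperature. A less electron-rich benzyl group on a lactam nitrogen usually needs hot TFA, which would hydrate or cyclise the prenyl alkene.
- C6 of the pyrazine is brominated at the pyrazinone stage, before the anisyl ether is present. An alkoxypyrazine is a poor substrate for electrophilic bromination, and N-bromosuccinimide would compete for the anisyl ring.
- The acid chloride is made with an α-chloroenamine, so no HCl is released onto the acid-labile lactim ether.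

**Route**

Step 1
Reactants: 1 2-bromo-6-iodoaniline; 2 tributyl(3-methylbut-2-en-1-yl)stannane
Product: 3 2-bromo-6-(3-methylbut-2-en-1-yl)aniline
Conditions: Pd(PPh3)4 (5 mol %), DMF, 90 °C
Reagents that add atoms: none
Why: Stille coupling; zerovalent palladium inserts into C–I far faster than into C–Br, and with triphenylphosphine-ligated palladium in DMF the allylic stannane should transfer the prenyl group through its tin-bearing carbon to give the linear isomer.

Step 2
Reactants: 3 2-bromo-6-(3-methylbut-2-en-1-yl)aniline
Product: 5 2-bromo-6-(3-methylbut-2-en-1-yl)-N-(2,4,6-trimethoxybenzyl)aniline, via imine 4 (not isolated)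
Conditions: 2,4,6-trimethoxybenzaldehyde, Ti(OiPr)4, THF, 60 °C; then NaBH4, EtOH, 0 °C to rt
Reagents that add atoms: 2,4,6-trimethoxybenzaldehyde, COc1cc(OC)c(C=O)c(OC)c1
Why: Reductive amination; Ti(OiPr)4 drives condensation of the hindered, weakly nucleophilic aniline with the electron-rich aldehyde, and NaBH4 reduces the imine without touching the aryl bromide or the trisubstituted alkene.

Step 3
Reactants: 5 2-bromo-6-(3-methylbut-2-en-1-yl)-N-(2,4,6-trimethoxybenzyl)aniline
Product: 6 2-(3-methylbut-2-en-1-yl)-6-(4,4,5,5-tetramethyl-1,3,2-dioxaborolan-2-yl)-N-(2,4,6-trimethoxybenzyl)aniline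
Conditions: B2pin2, PdCl2(dppf) (5 mol %), KOAc, 1,4-dioxane, 90 °C
Reagents that add atoms: bis(pinacolato)diboron, CC1(C)OB(OC1(C)C)B1OC(C)(C)C(C)(C)O1
Why: Miyaura borylation; oxidative addition at the aryl bromide, acetate-assisted transmetalation with the diboron and reductive elimination give the pinacol boronate, while the secondary N–H and the remote prenyl alkene are inert under KOAc.

Step 4
Reactants: 7 3-methylpyrazin-2(1H)-one
Product: 8 5-bromo-3-methylpyrazin-2(1H)-one
Conditions: NBS, DMF, 0 °C to rt
Reagents that add atoms: N-bromosuccinimide, O=C1CCC(=O)N1Br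
Why: Electrophilic bromination; the pyrazinone reacts as an enamide at C5, the β-carbon of the N1–C6=C5 unit, because C3 is blocked by the methyl group.

Step 5
Reactants: 8 5-bromo-3-methylpyrazin-2(1H)-one
Product: 9 5-methoxy-3-methylpyrazin-2(1H)-one
Conditions: NaOMe (5 equiv), CuBr (20 mol %), MeOH/DMF, 110 °C (sealed); AcOH to pH 6
Reagents that add atoms: sodium methoxide, [Na+].[O-]C
Why: Ullmann-type copper-catalysed methoxylation; monovalent copper couples the aryl bromide with methoxide even though the ring is present as its sodium salt, as bromophenolates do under the same conditions.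

Step 6
Reactants: 9 5-methoxy-3-methylpyrazin-2(1H)-one
Product: 10 6-bromo-5-methoxy-3-methylpyrazin-2(1H)-one
Conditions: NBS (1.0 equiv), DMF, −10 to 0 °C, dark
Reagents that add atoms: N-bromosuccinimide, O=C1CCC(=O)N1Br
Why: Electrophilic bromination; in the lactam tautomer C5=C6 is an enol ether, so bromine should enter at C6, the only ring C–H and ortho to the methoxy group.

Step 7
Reactants: 10 6-bromo-5-methoxy-3-methylpyrazin-2(1H)-one
Product: 11 2-bromo-3-methoxy-6-[(4-methoxybenzyl)oxy]-5-methylpyrazine
Conditions: PMBCl, Ag2CO3, toluene, 60 °C, dark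
Reagents that add atoms: 4-methoxybenzyl chloride, COc1ccc(CCl)cc1
Why: Silver-mediated O-alkylation of the ambident lactam; the silver salt in a non-polar solvent alkylates on oxygen, helped by the C6 bromine that shields N1, and the resulting lactim ether makes N1 a pyridine-type nitrogen.

Step 8
Reactants: 11 2-bromo-3-methoxy-6-[(4-methoxybenzyl)oxy]-5-methylpyrazine; 12 acrylic acid
Product: 13 (E)-3-{3-methoxy-6-[(4-methoxybenzyl)oxy]-5-methylpyrazin-2-yl}prop-2-enoic acid
Conditions: Pd(OAc)2 (5 mol %), P(o-tol)3 (10 mol %), Et3N, MeCN, 85 °C; citric acid to pH 4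
Reagents that add atoms: none
Why: Mizoroki–Heck reaction; oxidative addition into the C–Br bond next to the ring nitrogen, syn-insertion of acrylic acid and syn-β-hydride elimination give the (E)-acrylic acid directly, so no ester hydrolysis is needed.

Step 9
Reactants: 13 (E)-3-{3-methoxy-6-[(4-methoxybenzyl)oxy]-5-methylpyrazin-2-yl}prop-2-enoic acid; 6 2-(3-methylbut-2-en-1-yl)-6-(4,4,5,5-tetramethyl-1,3,2-dioxaborolan-2-yl)-N-(2,4,6-trimethoxybenzyl)aniline
Product: 15 (E)-3-{3-methoxy-6-[(4-methoxybenzyl)oxy]-5-methylpyrazin-2-yl}-N-[2-(3-methylbut-2-en-1-yl)-6-(4,4,5,5-tetramethyl-1,3,2-dioxaborolan-2-yl)phenyl]-N-(2,4,6-trimethoxybenzyl)prop-2-enamide (racemic N–aryl axis), via acid chloride 14 (not isolated)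
Conditions: 1-chloro-N,N,2-trimethylprop-1-en-1-amine, CH2Cl2, 0 °C to rt; then 6, pyridine, DMAP (cat.), 0 to 40 °C
Reagents that add atoms: 1-chloro-N,N,2-trimethylprop-1-en-1-amine, CC(C)=C(Cl)N(C)C (supplies the chlorine of 14 only; nothing from it remains in 15)
Why: Amide formation through the acid chloride; the α-chloroenamine makes the chloride under neutral conditions and the hindered secondary aniline is then acylated with pyridine/DMAP catalysis, as N-alkyl-2,6-disubstituted anilines are with reactive acid chlorides.

Step 10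
Reactants: 15 the racemic-axis amide
Product: 16 (aR)-atropisomer of 15 (predicted descriptor; the atropisomer that cyclises to the (S)-oxindole)
Conditions: preparative chiral SFC (amylose tris(3,5-dimethylphenylcarbamate) phase, CO2/i-PrOH), 25 °C; fractions kept below 30 °C
Reagents that add atoms: none
Why: Resolution of atropisomers on a chiral stationary phase; the N–aryl bond of this N-benzyl 2,6-disubstituted anilide should be a stable axis (rotation barrier expected near 30 kcal/mol), and because the next step can only occur on the alkene face beside the metallated ortho carbon, this axis decides the C3 configuration.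

Step 11
Reactants: 16 (aR)-atropisomer of the boryl acrylamide
Product: 17 (3S)-3-({3-methoxy-6-[(4-methoxybenzyl)oxy]-5-methylpyrazin-2-yl}methyl)-7-(3-methylbut-2-en-1-yl)-1-(2,4,6-trimethoxybenzyl)-1,3-dihydro-2H-indol-2-one
Conditions: [RhCl(C2H4)2]2 (2.5 mol %), 2,5-diphenylbicyclo[2.2.2]octa-2,5-diene (enantiomer matched to the axis, 5.5 mol %), KOH (10 mol %), 1,4-dioxane/H2O (10:1), 45 °C; pH 7 phosphate work-up
Reagents that add atoms: none
Why: Proposed new method: the hydroxorhodium complex (monovalent rhodium) transmetalates with the aryl boronate, the arylrhodium inserts the tethered (E)-alkene syn so that the aryl carbon bonds to the amide α-carbon (future C3), and the alkylrhodium next to the pyrazine, held as an aza-enolate on N1, is protonated by water, which regenerates Rh–OH. The closest known reaction type is the intermolecular enantioselective Hayashi–Miyaura-type addition of arylboron reagents to 2-alkenylazines under rhodium/chiral-diene catalysis; a tethered, lactam-forming version on an acrylanilide has not been shown. The oxindole ring closes 5-exo-trig, the mode that the short anilide tether allows for a syn-insertion and that places rhodium where the azine can stabilise it, whereas 6-endo closure would need aryl delivery to the pyrazine-bearing carbon. The C3 centre is set in the insertion by the N–aryl axis of 16: the metallated ortho carbon can reach only the alkene face on its own side of the amide plane, so (aR)-16 should give (S)-17, and the diene ligand is the enantiomer matched to that face. The step needs insertion to beat protodemetalation, protonation to beat β-hydride elimination (which would give the 3-alkylidene oxindole) and no enolisation of the acidic C3–H; the N-benzyl tertiary anilide keeps aryl and alkene syn, the doubly activated alkene should insert quickly, the N1-bound aza-enolate has no easy β-hydride path, and only catalytic hydroxide at 45 °C is present.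

Step 12
Reactants: 17 the protected (3S)-oxindole
Product: 18 astepyrazinol B, (3S)-3-[(3-methoxy-5-methyl-6-oxo-1,6-dihydropyrazin-2-yl)methyl]-7-(3-methylbut-2-en-1-yl)-1,3-dihydro-2H-indol-2-one
Conditions: TFA/CH2Cl2 (1:9), 1,3-dimethoxybenzene (10 equiv), 0 °C to rt; aq. NaHCO3
Reagents that add atoms: none
Why: Acidolysis (SN1 cleavage) of the lactim 4-methoxybenzyl ether and of the N-(2,4,6-trimethoxybenzyl) lactam, both of which should ionise in dilute TFA with the arene trapping the benzylic cations, conditions under which the prenyl alkene, the methyl lactim ether and the C3–H centre are expected to persist.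

**Compound list**

1 | 2-bromo-6-iodoaniline | Nc1c(Br)cccc1I | starting material
2 | tributyl(3-methylbut-2-en-1-yl)stannane | CCCC[Sn](CCCC)(CCCC)CC=C(C)C | starting material
3 | 2-bromo-6-(3-methylbut-2-en-1-yl)aniline | Nc1c(Br)cccc1CC=C(C)C | intermediate
4 | (E)-N-[2-bromo-6-(3-methylbut-2-en-1-yl)phenyl]-1-(2,4,6-trimethoxyphenyl)methanimine | COc1cc(OC)c(/C=N/c2c(Br)cccc2CC=C(C)C)c(OC)c1 | intermediate (not isolated)
5 | 2-bromo-6-(3-methylbut-2-en-1-yl)-N-(2,4,6-trimethoxybenzyl)aniline | COc1cc(OC)c(CNc2c(Br)cccc2CC=C(C)C)c(OC)c1 | intermediate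
6 | 2-(3-methylbut-2-en-1-yl)-6-(4,4,5,5-tetramethyl-1,3,2-dioxaborolan-2-yl)-N-(2,4,6-trimethoxybenzyl)aniline | COc1cc(OC)c(CNc2c(B3OC(C)(C)C(C)(C)O3)cccc2CC=C(C)C)c(OC)c1 | intermediate
7 | 3-methylpyrazin-2(1H)-one | Cc1ncc[nH]c1=O | starting material
8 | 5-bromo-3-methylpyrazin-2(1H)-one | Cc1nc(Br)c[nH]c1=O | intermediate
9 | 5-methoxy-3-methylpyrazin-2(1H)-one | COc1c[nH]c(=O)c(C)n1 | intermediate
10 | 6-bromo-5-methoxy-3-methylpyrazin-2(1H)-one | COc1nc(C)c(=O)[nH]c1Br | intermediate
11 | 2-bromo-3-methoxy-6-[(4-methoxybenzyl)oxy]-5-methylpyrazine | COc1nc(C)c(OCc2ccc(OC)cc2)nc1Br | intermediate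
12 | acrylic acid | C=CC(=O)O | starting material
13 | (E)-3-{3-methoxy-6-[(4-methoxybenzyl)oxy]-5-methylpyrazin-2-yl}prop-2-enoic acid | COc1nc(C)c(OCc2ccc(OC)cc2)nc1/C=C/C(=O)O | intermediate
14 | (E)-3-{3-methoxy-6-[(4-methoxybenzyl)oxy]-5-methylpyrazin-2-yl}prop-2-enoyl chloride | COc1nc(C)c(OCc2ccc(OC)cc2)nc1/C=C/C(Cl)=O | intermediate (not isolated)
15 | (E)-3-{3-methoxy-6-[(4-methoxybenzyl)oxy]-5-methylpyrazin-2-yl}-N-[2-(3-methylbut-2-en-1-yl)-6-(4,4,5,5-tetramethyl-1,3,2-dioxaborolan-2-yl)phenyl]-N-(2,4,6-trimethoxybenzyl)prop-2-enamide, racemic N–aryl axis | COc1nc(C)c(OCc2ccc(OC)cc2)nc1/C=C/C(=O)N(Cc3c(OC)cc(OC)cc3OC)c4c(CC=C(C)C)cccc4B5OC(C)(C)C(C)(C)O5 | intermediate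
16 | (aR)-atropisomer of 15 about the N–aryl bond (predicted descriptor; SMILES cannot encode the axis) | COc1nc(C)c(OCc2ccc(OC)cc2)nc1/C=C/C(=O)N(Cc3c(OC)cc(OC)cc3OC)c4c(CC=C(C)C)cccc4B5OC(C)(C)C(C)(C)O5 | intermediate (key-step precursor)
17 | (3S)-3-({3-methoxy-6-[(4-methoxybenzyl)oxy]-5-methylpyrazin-2-yl}methyl)-7-(3-methylbut-2-en-1-yl)-1-(2,4,6-trimethoxybenzyl)-1,3-dihydro-2H-indol-2-one | COc1nc(C)c(OCc2ccc(OC)cc2)nc1C[C@@H]1C(=O)N(Cc3c(OC)cc(OC)cc3OC)c4c(CC=C(C)C)cccc41 | intermediate (key-step product)
18 | astepyrazinol B, (3S)-3-[(3-methoxy-5-methyl-6-oxo-1,6-dihydropyrazin-2-yl)methyl]-7-(3-methylbut-2-en-1-yl)-1,3-dihydro-2H-indol-2-one | COc1nc(C)c(=O)[nH]c1C[C@@H]1C(=O)Nc2c(CC=C(C)C)cccc21 | target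

**Step count and risks**

Total step count: 12 (eleven reactions and one chromatographic resolution). Longest linear sequence: 9 steps (7 to 18, steps 4 to 12); the aniline branch (steps 1 to 3) joins at step 9.

Steps most likely to fail:

1. Step 11 (Proposed new method). The arylrhodium may be protonated before it inserts, the alkylrhodium may lose β-hydride to give the alkylidene, or configuration may erode by enolisation. The fallback makes the same C3–C3a bond by known palladium chemistry and sets out from 5 with acid chloride 14. Acylation of 5 with 14 (pyridine, DMAP, CH2Cl2, 40 °C) should give the (E)-N-(2-bromoaryl)acrylamide F1. An intramolecular Mizoroki–Heck reaction (Pd(OAc)2, PPh3, Et3N, MeCN, 80 °C) closes the ring 5-exo and β-hydride elimination gives the 3-(pyrazinylmethylidene)oxindole F2. Conjugate reduction with NaBH4 (THF/MeOH, 0 °C) gives the racemic oxindole F3. Preparative chiral SFC then returns the (S)-enantiomer, compound 17; the (R)-enantiomer can be racemised with a catalytic amine base and separated again.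

2. Step 5. Copper-mediated C–O coupling may be sluggish on the electron-rich pyrazinolate, with hydrodebromination competing. The fallback sets out from 8 and couples on the O-protected ring instead. O-alkylation (PMBCl, Ag2CO3, toluene, 60 °C) gives 5-bromo-2-[(4-methoxybenzyl)oxy]-3-methylpyrazine F4. Palladium-catalysed C–O coupling with methanol (Pd2(dba)3, tBuBrettPhos, NaOtBu, MeOH, 1,4-dioxane, 50 °C) gives 5-methoxy-2-[(4-methoxybenzyl)oxy]-3-methylpyrazine F5. Brief TFA/CH2Cl2 with 1,3-dimethoxybenzene at 0 °C removes the benzyl ether and comes back to the route at 9.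

3. Step 12. Acid-promoted hydration or cyclisation of the prenyl alkene may overtake the slower loss of the N-benzyl group. The fallback sets out from 17 and removes the two groups by different mechanisms. TFA (1% v/v) in CH2Cl2 with 1,3-dimethoxybenzene at 0 °C cleaves only the lactim ether and gives the N-(2,4,6-trimethoxybenzyl) pyrazinone F6. Oxidative N-debenzylation with (NH4)2Ce(NO3)6 in MeCN/H2O at 0 °C, a known cleavage of electron-rich N-benzyl lactams, then gives 18.

Further compounds

F1 | step 11 | (E)-N-[2-bromo-6-(3-methylbut-2-en-1-yl)phenyl]-3-{3-methoxy-6-[(4-methoxybenzyl)oxy]-5-methylpyrazin-2-yl}-N-(2,4,6-trimethoxybenzyl)prop-2-enamide | COc1nc(C)c(OCc2ccc(OC)cc2)nc1/C=C/C(=O)N(Cc3c(OC)cc(OC)cc3OC)c4c(CC=C(C)C)cccc4Br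
F2 | step 11 | 3-({3-methoxy-6-[(4-methoxybenzyl)oxy]-5-methylpyrazin-2-yl}methylidene)-7-(3-methylbut-2-en-1-yl)-1-(2,4,6-trimethoxybenzyl)-1,3-dihydro-2H-indol-2-one (alkene geometry not relevant) | COc1nc(C)c(OCc2ccc(OC)cc2)nc1C=C1C(=O)N(Cc3c(OC)cc(OC)cc3OC)c4c(CC=C(C)C)cccc41
F3 | step 11 | racemic 3-({3-methoxy-6-[(4-methoxybenzyl)oxy]-5-methylpyrazin-2-yl}methyl)-7-(3-methylbut-2-en-1-yl)-1-(2,4,6-trimethoxybenzyl)-1,3-dihydro-2H-indol-2-one | COc1nc(C)c(OCc2ccc(OC)cc2)nc1CC1C(=O)N(Cc3c(OC)cc(OC)cc3OC)c4c(CC=C(C)C)cccc41
F4 | step 5 | 5-bromo-2-[(4-methoxybenzyl)oxy]-3-methylpyrazine | Cc1nc(Br)cnc1OCc1ccc(OC)cc1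
F5 | step 5 | 5-methoxy-2-[(4-methoxybenzyl)oxy]-3-methylpyrazine | COc1cnc(OCc2ccc(OC)cc2)c(C)n1
F6 | step 12 | (3S)-3-[(3-methoxy-5-methyl-6-oxo-1,6-dihydropyrazin-2-yl)methyl]-7-(3-methylbut-2-en-1-yl)-1-(2,4,6-trimethoxybenzyl)-1,3-dihydro-2H-indol-2-one | COc1nc(C)c(=O)[nH]c1C[C@@H]1C(=O)N(Cc2c(OC)cc(OC)cc2OC)c3c(CC=C(C)C)cccc31
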